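Everything rests on disconnecting the N–C3 bond of the nitrogen ring (ring B) together with the C1–CH3 bond. The key step exploits that imine carbon C1 sits on arene carbon C8a, ortho to the C4a–C4–C3 chain: a nitrile on C8a takes up methyllithium, and the nitrogen of the resulting N-lithio ketimine displaces chloride from (R)-configured C3 in a 6-exo SN2 closure. One operation thus creates the C1 methyl, the C1=N bond, ring B and, by inversion, the (S)-stereocentre; acidic work-up frees the naphthol. The precursor is a fully assembled biaryl benzonitrile with a 2-chloropropyl side chain, made by Negishi coupling of two short fragments.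

Key step: step 9

Remark on numbering: isoquinoline numbering is used for the heterobicycle (C1, N2, C3, C4, C4a, C5 to C8, C8a; ring A is the arene, ring B the nitrogen ring), and primed numbers are used for the naphthalene.

Assumption: the target structure defines no configuration for the biaryl axis (C7–C2'), so the axis is treated as not stereodefined and only C3 (S) is controlled.

Step 1
Reactants: 1 2-methoxy-4-methylbenzoic acid
Product: 3 N,N-diethyl-2-methoxy-4-methylbenzamide, via acid chloride 2 (not isolated)
Conditions: SOCl2, cat. DMF, toluene, 70 °C; then Et2NH (3 equiv), CH2Cl2, 0 °C → rt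
Reagents that add atoms: diethylamine, CCNCC
Why: Amide formation through the acid chloride is routine and installs the diethylamide that serves as directing group in step 2 and as acyl donor in step 3.

Step 2
Reactants: 3 N,N-diethyl-2-methoxy-4-methylbenzamide; 4 allyl bromide
Product: 7 N,N-diethyl-2-methoxy-4-methyl-6-(prop-2-en-1-yl)benzamide, via aryllithium 5 (not isolated), via arylmagnesium bromide 6 (not isolated)
Conditions: s-BuLi (1.1 equiv), TMEDA, THF, −78 °C; MgBr2·OEt2, −78 → 0 °C; then 4, 0 °C → rt
Reagents that add atoms: none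
Why: Directed ortho-metalation should remove the only hydrogen ortho to the diethylamide (the strongest director present), and transmetalation to magnesium should give clean allylation without halogen–metal exchange.

Step 3
Reactants: 7 N,N-diethyl-2-methoxy-4-methyl-6-(prop-2-en-1-yl)benzamide
Product: 9 8-methoxy-1-(methoxymethoxy)-6-methylnaphthalene, via lithium naphtholate 8 (not isolated)
Conditions: LDA (2.2 equiv), THF, −78 °C → rt; then MOMCl (4 equiv), DMPU, 0 °C → rt
Reagents that add atoms: chloromethyl methyl ether, COCCl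
Why: In this anionic benzannulation of an ortho-allylbenzamide, LDA removes the benzylic–allylic proton, the terminal carbon of the allyl anion acylates on the amide to close the six-membered ring, and loss of diethylamide with tautomerisation gives the naphtholate, which is O-alkylated in the same flask (Williamson-type etherification).

Step 4
Reactants: 10 1-bromo-3,5-dimethoxybenzene; 11 (S)-propylene oxide
Product: 13 (2S)-1-(3,5-dimethoxyphenyl)propan-2-ol, via Grignard reagent 12 (not isolated)
Conditions: Mg, THF, reflux; then CuI (10 mol%), 11, −30 → 0 °C; aq. NH4Cl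
Reagents that add atoms: none
Why: CuI-catalysed epoxide opening by the aryl Grignard reagent occurs at the unsubstituted carbon, so the stereocentre of the (S)-epoxide is carried over untouched as the (S)-carbinol.

Step 5
Reactants: 13 (2S)-1-(3,5-dimethoxyphenyl)propan-2-ol
Product: 15 (2S)-1-(4-iodo-3,5-dimethoxyphenyl)propan-2-ol, via dilithio species 14 (not isolated)
Conditions: n-BuLi (2.3 equiv), THF, 0 °C → rt; then ICH2CH2I, −78 °C → rt; aq. Na2S2O3
Reagents that add atoms: 1,2-diiodoethane, ICCI
Why: After the first equivalent of base forms the alkoxide, directed ortho-metalation should occur at the position flanked by both methoxy groups (the cooperative site of resorcinol dimethyl ethers), and 1,2-diiodoethane iodinates the aryllithium without oxidising the alkoxide.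

Step 6
Reactants: 15 (2S)-1-(4-iodo-3,5-dimethoxyphenyl)propan-2-ol
Product: 16 5-[(2R)-2-chloropropyl]-2-iodo-1,3-dimethoxybenzene
Conditions: PPh3 (1.3 equiv), NCS (1.3 equiv), THF, 0 °C → rt
Reagents that add atoms: N-chlorosuccinimide, O=C1CCC(=O)N1Cl
Why: Appel-type chlorination proceeds by SN2 attack of chloride on the alkoxyphosphonium salt and should therefore invert the (S)-alcohol to the (R)-chloride, aryl participation being disfavoured because the ring carbon bearing the chain is meta to both methoxy groups.

Step 7
Reactants: 16 5-[(2R)-2-chloropropyl]-2-iodo-1,3-dimethoxybenzene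
Product: 18 6-[(2R)-2-chloropropyl]-3-iodo-2,4-dimethoxybenzonitrile, via N-chlorosulfonyl amide 17 (not isolated)
Conditions: ClSO2NCO (1.2 equiv), CH2Cl2, 0 °C → rt; then DMF, 0 °C → rt; ice-water
Reagents that add atoms: chlorosulfonyl isocyanate, O=C=NS(=O)(=O)Cl
Why: Electrophilic aromatic cyanation with chlorosulfonyl isocyanate (Friedel–Crafts-type amidation, then DMF-induced loss of chlorosulfonic acid) can only attack the two equivalent free positions, each ortho to one methoxy group and para to the other, so a single regioisomer should result.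

Step 8
Reactants: 9 8-methoxy-1-(methoxymethoxy)-6-methylnaphthalene; 18 6-[(2R)-2-chloropropyl]-3-iodo-2,4-dimethoxybenzonitrile
Product: 21 6-[(2R)-2-chloropropyl]-2,4-dimethoxy-3-[8-methoxy-1-(methoxymethoxy)-6-methylnaphthalen-2-yl]benzonitrile, via aryllithium 19 (not isolated), via arylzinc chloride 20 (not isolated)
Conditions: 9 (1.3 equiv), n-BuLi (1.25 equiv), TMEDA, THF, 0 °C; ZnCl2, 0 °C → rt; then 18, Pd2(dba)3 (2 mol%), SPhos (8 mol%), THF, 60 °C
Reagents that add atoms: none
Why: The MOM ether directs lithiation to C2' (C8' is blocked), the derived arylzinc tolerates the nitrile and the secondary chloride, and Negishi coupling with the SPhos-ligated zerovalent palladium catalyst, which inserts only into the aryl C–I bond, should forge the tri-ortho-substituted biaryl.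

Step 9
Reactants: 21 6-[(2R)-2-chloropropyl]-2,4-dimethoxy-3-[8-methoxy-1-(methoxymethoxy)-6-methylnaphthalen-2-yl]benzonitrile
Product: 24 2-[(3S)-6,8-dimethoxy-1,3-dimethyl-3,4-dihydroisoquinolin-7-yl]-8-methoxy-6-methylnaphthalen-1-ol, via N-lithio ketimine 22 (not isolated), via MOM-protected imine 23 (not isolated)
Conditions: MeLi (1.3 equiv), Et2O/THF, −78 → 0 °C; then DMPU, 50 °C; then MeOH, 3 M HCl, 45 °C; aq. NaHCO3
Reagents that add atoms: methyllithium, [Li]C
Why: MeLi adds to the nitrile to give N-lithio ketimine 22 (new C1–CH3 and C1=N bonds), whose nitrogen then attacks C3 from the side opposite to chloride and expels LiCl. The closest known reaction type is the addition of organolithium or Grignard reagents to ω-halo nitriles, which gives 1-pyrrolines and tetrahydropyridines by the same N-alkylation of a metallo-ketimine. Ring B closes in the 6-exo-tet mode. The C3 stereocentre is controlled by the substrate: the SN2 displacement inverts the (R)-chloride to the (S)-configured C3, and nothing afterwards touches it. The step needs addition to the nitrile over deprotonation and N-alkylation over elimination; the nitrile has no α-hydrogen, MeLi is a poor kinetic base that leaves a secondary chloride alone at low temperature, and ionisation at C3 is not assisted because arene carbon C4a is meta to both methoxy groups. Methanolic HCl then cleaves the MOM acetal while the cyclic imine is held as its iminium salt.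

Compound list
1 | 2-methoxy-4-methylbenzoic acid | Cc1ccc(C(=O)O)c(OC)c1 | starting material
2 | 2-methoxy-4-methylbenzoyl chloride | Cc1ccc(C(=O)Cl)c(OC)c1 | intermediate
3 | N,N-diethyl-2-methoxy-4-methylbenzamide | CCN(CC)C(=O)c1ccc(C)cc1OC | intermediate
4 | allyl bromide (3-bromoprop-1-ene) | C=CCBr | starting material
5 | [2-(diethylcarbamoyl)-3-methoxy-5-methylphenyl]lithium | CCN(CC)C(=O)c1c([Li])cc(C)cc1OC | intermediate
6 | [2-(diethylcarbamoyl)-3-methoxy-5-methylphenyl]magnesium bromide | CCN(CC)C(=O)c1c([Mg]Br)cc(C)cc1OC | intermediate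
7 | N,N-diethyl-2-methoxy-4-methyl-6-(prop-2-en-1-yl)benzamide | CCN(CC)C(=O)c1c(CC=C)cc(C)cc1OC | intermediate
8 | lithium 8-methoxy-6-methylnaphthalen-1-olate | [Li+].COc1cc(C)cc2cccc([O-])c12 | intermediate
9 | 8-methoxy-1-(methoxymethoxy)-6-methylnaphthalene | COCOc1cccc2cc(C)cc(OC)c12 | intermediate
10 | 1-bromo-3,5-dimethoxybenzene | COc1cc(Br)cc(OC)c1 | starting material
11 | (S)-propylene oxide, (2S)-2-methyloxirane | C[C@H]1CO1 | starting material
12 | (3,5-dimethoxyphenyl)magnesium bromide | COc1cc([Mg]Br)cc(OC)c1 | intermediate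
13 | (2S)-1-(3,5-dimethoxyphenyl)propan-2-ol | C[C@H](O)Cc1cc(OC)cc(OC)c1 | intermediate
14 | lithium (2S)-1-(4-lithio-3,5-dimethoxyphenyl)propan-2-olate | C[C@H](O[Li])Cc1cc(OC)c([Li])c(OC)c1 | intermediate
15 | (2S)-1-(4-iodo-3,5-dimethoxyphenyl)propan-2-ol | C[C@H](O)Cc1cc(OC)c(I)c(OC)c1 | intermediate
16 | 5-[(2R)-2-chloropropyl]-2-iodo-1,3-dimethoxybenzene | C[C@@H](Cl)Cc1cc(OC)c(I)c(OC)c1 | intermediate
17 | 6-[(2R)-2-chloropropyl]-N-(chlorosulfonyl)-3-iodo-2,4-dimethoxybenzamide | C[C@@H](Cl)Cc1cc(OC)c(I)c(OC)c1C(=O)NS(=O)(=O)Cl | intermediate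
18 | 6-[(2R)-2-chloropropyl]-3-iodo-2,4-dimethoxybenzonitrile | C[C@@H](Cl)Cc1cc(OC)c(I)c(OC)c1C#N | intermediate
19 | [8-methoxy-1-(methoxymethoxy)-6-methylnaphthalen-2-yl]lithium | COCOc1c([Li])ccc2cc(C)cc(OC)c12 | intermediate
20 | [8-methoxy-1-(methoxymethoxy)-6-methylnaphthalen-2-yl]zinc chloride | COCOc1c([Zn]Cl)ccc2cc(C)cc(OC)c12 | intermediate
21 | 6-[(2R)-2-chloropropyl]-2,4-dimethoxy-3-[8-methoxy-1-(methoxymethoxy)-6-methylnaphthalen-2-yl]benzonitrile | C[C@@H](Cl)Cc1cc(OC)c(-c2ccc3cc(C)cc(OC)c3c2OCOC)c(OC)c1C#N | intermediate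
22 | N-lithio imine of 1-{6-[(2R)-2-chloropropyl]-2,4-dimethoxy-3-[8-methoxy-1-(methoxymethoxy)-6-methylnaphthalen-2-yl]phenyl}ethan-1-one | C[C@@H](Cl)Cc1cc(OC)c(-c2ccc3cc(C)cc(OC)c3c2OCOC)c(OC)c1C(C)=N[Li] | intermediate
23 | (3S)-6,8-dimethoxy-7-[8-methoxy-1-(methoxymethoxy)-6-methylnaphthalen-2-yl]-1,3-dimethyl-3,4-dihydroisoquinoline | COc1cc2c(c(OC)c1-c1ccc3cc(C)cc(OC)c3c1OCOC)C(C)=N[C@@H](C)C2 | intermediate
24 | 2-[(3S)-6,8-dimethoxy-1,3-dimethyl-3,4-dihydroisoquinolin-7-yl]-8-methoxy-6-methylnaphthalen-1-ol | COc1cc2c(c(OC)c1-c1ccc3cc(C)cc(OC)c3c1O)C(C)=N[C@@H](C)C2 | target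

Total step count: 9. Longest linear sequence: 6 steps (steps 4 to 9).

Steps most likely to fail

Step 9 (ring closure). Substitution at the secondary carbon may be slow in the warm phase, so that benzylic deprotonation with loss of HCl competes with ring closure. The fallback sets out from 21 and comes back to the route at 23. MeLi is added at −78 → 0 °C and the mixture is quenched cold with aqueous citric acid, so that the ketimine is hydrolysed to 1-{6-[(2R)-2-chloropropyl]-2,4-dimethoxy-3-[8-methoxy-1-(methoxymethoxy)-6-methylnaphthalen-2-yl]phenyl}ethan-1-one F1. NaN3 in DMF at 60 °C then displaces chloride with inversion to give 1-{6-[(2S)-2-azidopropyl]-2,4-dimethoxy-3-[8-methoxy-1-(methoxymethoxy)-6-methylnaphthalen-2-yl]phenyl}ethan-1-one F2. PPh3 in THF at 50 °C (Staudinger reduction followed by intramolecular aza-Wittig condensation) should close ring B to 23, which is taken to 24 by the same methanolic HCl treatment.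

Step 8 (biaryl coupling). Transmetalation and reductive elimination at the tri-ortho-substituted axis may be slow, so that protodemetalation and homocoupling of the arylzinc take over. The fallback sets out from 9 and comes back at 21. Aryllithium 19 is trapped with 2-isopropoxy-4,4,5,5-tetramethyl-1,3,2-dioxaborolane and isolated as 2-[8-methoxy-1-(methoxymethoxy)-6-methylnaphthalen-2-yl]-4,4,5,5-tetramethyl-1,3,2-dioxaborolane F3. Suzuki–Miyaura coupling of F3 with 18 (Pd(OAc)2, SPhos, K3PO4, toluene/water, 80 °C) should then give 21.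

Step 7 (cyanation). Acylation at the hindered position next to the side chain may be sluggish, and ipso attack with loss of iodine may compete. The fallback sets out from 16 and comes back at 18. Vilsmeier–Haack formylation (POCl3, DMF, 0 → 60 °C) should give 6-[(2R)-2-chloropropyl]-3-iodo-2,4-dimethoxybenzaldehyde F4, which is converted into nitrile 18 by oxidative amination with iodine in aqueous ammonia/THF at rt.

Further compounds
F1 | step 9 | 1-{6-[(2R)-2-chloropropyl]-2,4-dimethoxy-3-[8-methoxy-1-(methoxymethoxy)-6-methylnaphthalen-2-yl]phenyl}ethan-1-one | C[C@@H](Cl)Cc1cc(OC)c(-c2ccc3cc(C)cc(OC)c3c2OCOC)c(OC)c1C(C)=O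
F2 | step 9 | 1-{6-[(2S)-2-azidopropyl]-2,4-dimethoxy-3-[8-methoxy-1-(methoxymethoxy)-6-methylnaphthalen-2-yl]phenyl}ethan-1-one | C[C@H](N=[N+]=[N-])Cc1cc(OC)c(-c2ccc3cc(C)cc(OC)c3c2OCOC)c(OC)c1C(C)=O
F3 | step 8 | 2-[8-methoxy-1-(methoxymethoxy)-6-methylnaphthalen-2-yl]-4,4,5,5-tetramethyl-1,3,2-dioxaborolane | COCOc1c(B2OC(C)(C)C(C)(C)O2)ccc2cc(C)cc(OC)c12
F4 | step 7 | 6-[(2R)-2-chloropropyl]-3-iodo-2,4-dimethoxybenzaldehyde | C[C@@H](Cl)Cc1cc(OC)c(I)c(OC)c1C=O
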